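**Retrosynthetic overview**

1. Target ⇐ global desilylation; the C8 ester bond ⇐ decalinol core + bis-silylated (S)-3,4-dihydroxy-2-methylidenebutanoic acid (asymmetric Morita–Baylis–Hillman reaction).
2. Decalinol core ⇐ acyclic (3Z,5E)-trienal that already carries the acrylate. Both rings form in one operation: ring A first (C1–C6, intramolecular conjugate-ene reaction of the prenyl olefin with the enal), ring B second (C8–C9, type 2 carbonyl-ene reaction giving the axial 8-OH and the C10=C14 methylene).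
3. Trienal ⇐ Stille coupling (C7–C11) ⇐ syn-hydrostannation of an enyne acetal (C6=C7 geometry) ⇐ Sonogashira coupling (C5–C6) ⇐ carbocupration/iodination of a propargyl silyl ether (C4=C5 geometry).

Assumption: the SMILES is taken literally, i.e. a trans-fused octalin with the acrylic acid (C7) and the acyloxy group (C8) trans-diaxial and an (S)-carbinol in the side chain; positions are given in cadinane numbering (C1/C6 ring fusion, C4=C5 ring alkene bearing C15H2OH, C7 acrylic acid C11–C13, C8 ester oxygen, C10=C14 methylene).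

**Route**

Step 1
Reactants: 1 5-bromo-2-methylpent-2-ene; 2 tert-butyldimethyl(prop-2-yn-1-yloxy)silane
Product: 5 (E)-tert-butyl{[2-(iodomethylidene)-6-methylhept-5-en-1-yl]oxy}dimethylsilane (iodine cis to the 4-methylpent-3-enyl chain), via homoprenylmagnesium bromide 3 (not isolated), via alkenylcopper 4 (not isolated)
Conditions: 1, Mg, Et2O; CuBr·SMe2, Et2O/Me2S, −45 °C; 2, −25 °C; I2, −78 → 0 °C
Reagents that add atoms: iodine, II
Why: Normant carbocupration: the alkylcopper adds syn across the terminal alkyne with carbon going to the internal position (non-chelating bulky silyl ether in Et2O), and iodinolysis of the C–Cu bond with retention puts iodine cis to the homoprenyl chain, which is the C4=C5 geometry ring A needs.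

Step 2
Reactants: 5 (E)-vinyl iodide; 6 3,3-diethoxyprop-1-yne
Product: 7 (4E)-5-{[tert-butyl(dimethyl)silyl]oxymethyl}-1,1-diethoxy-9-methyldeca-4,8-dien-2-yne
Conditions: PdCl2(PPh3)2 (3 mol %), CuI (6 mol %), Et3N, THF, rt
Reagents that add atoms: none
Why: Sonogashira coupling of a vinyl iodide with a terminal alkyne proceeds with retention of alkene geometry and tolerates the acetal and the silyl ether.

Step 3
Reactants: 7 enyne acetal
Product: 8 tributyl[(2E,4E)-5-{[tert-butyl(dimethyl)silyl]oxymethyl}-1,1-diethoxy-9-methyldeca-2,4,8-trien-2-yl]stannane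
Conditions: Bu3SnH, Mo(CO)3(CNtBu)3 (5 mol %), hydroquinone (10 mol %), THF, 55 °C
Reagents that add atoms: tributylstannane, CCCC[SnH](CCCC)CCCC
Why: Molybdenum-catalysed hydrostannation is a syn H–Sn addition that places tin on the alkyne carbon next to the oxygen-bearing propargylic carbon, so H6 ends cis to tin and the acetal carbon (future C8) ends cis to C5.

Step 4
Reactants: 9 2-bromoprop-2-enoic acid
Product: 10 tri(propan-2-yl)silyl 2-bromoprop-2-enoate
Conditions: iPr3SiCl, Et3N, CH2Cl2, 0 °C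
Reagents that add atoms: chlorotri(propan-2-yl)silane, CC(C)[Si](Cl)(C(C)C)C(C)C
Why: Silyl ester formation from the acid and a silyl chloride; the bulky silyl ester survives the coupling and Lewis-acid steps and is removed together with the silyl ethers in the last step.

Step 5
Reactants: 8 alkenylstannane; 10 silyl 2-bromoacrylate
Product: 11 tri(propan-2-yl)silyl (3Z,5E)-6-{[tert-butyl(dimethyl)silyl]oxymethyl}-3-(diethoxymethyl)-10-methyl-2-methylideneundeca-3,5,9-trienoate
Conditions: Pd2(dba)3 (5 mol %), AsPh3 (20 mol %), CuI (20 mol %), DMF, 40 °C, dark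
Reagents that add atoms: none
Why: Stille coupling (copper-assisted, suited to hindered α-substituted alkenylstannanes) replaces tin by the acrylate carbon C11 with retention, so the acetal carbon stays cis to C5 (3Z).

Step 6
Reactants: 11 triene acetal
Product: 12 tri(propan-2-yl)silyl (3Z,5E)-6-{[tert-butyl(dimethyl)silyl]oxymethyl}-3-formyl-10-methyl-2-methylideneundeca-3,5,9-trienoate (formyl group cis to the dienyl chain)
Conditions: (CO2H)2, H2O, SiO2, CH2Cl2, 0 °C; kept cold and used at once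
Reagents that add atoms: water, O
Why: Acid-catalysed hydrolysis of an allylic acetal is fast under conditions too mild to isomerise the (Z)-enal or to touch the silyl ether and the silyl ester.

Step 7
Reactants: 12 (3Z,5E)-trienal
Product: 14 tri(propan-2-yl)silyl 2-[(1R,2S,4aS,8aS)-7-{[tert-butyl(dimethyl)silyl]oxymethyl}-2-hydroxy-4-methylidene-1,2,3,4,4a,5,6,8a-octahydronaphthalen-1-yl]prop-2-enoate (trans ring fusion; acrylate and OH trans-diaxial), via monocyclic aldehyde 13 (not isolated)
Conditions: (S)-3,3-diphenyl-1-(2-methylphenyl)tetrahydro-1H,3H-pyrrolo[1,2-c][1,3,2]oxazaborole·HNTf2 (20 mol %), CH2Cl2, −78 °C; then Me2AlCl (1.5 equiv), −78 → −20 °C; aq. Rochelle salt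
Reagents that add atoms: none
Why: Proposed new method: the boron cation binds the formyl oxygen of the α-substituted enal (s-trans, formyl C–H···O contact, one face of C6 shielded by the catalyst aryl group) and the tethered trisubstituted olefin adds to the open face of C6 in a concerted, suprafacial intramolecular conjugate-ene reaction through a half-chair with both π-systems pseudo-equatorial, which forms ring A with trans C1/C6 (1S,6S) and, because the formyl group is cis to C5 in the (3Z)-enal and the allylic hydrogen is delivered to C7 on the same face as C1, fixes C7 as R (acrylate later axial), after which Me2AlCl activates aldehyde 13 for a type 2 carbonyl-ene closure of ring B through a trans-fused chair in which the C=O must be axial to reach the allylic methyl hydrogen, giving the axial (8S)-OH and the exocyclic methylene; the closest known reaction types are the Me2AlCl-promoted sequential ene annulation of alkenes with enals (conjugate-ene then type 2 carbonyl-ene), the trans-selective Lewis-acid ene cyclisation of activated 1,7-dienes, and face-selective activation of α-substituted enals by chiral oxazaborolidinium cations.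

Step 8
Reactants: 15 {[tert-butyl(dimethyl)silyl]oxy}acetaldehyde; 16 1,1,1,3,3,3-hexafluoropropan-2-yl prop-2-enoate
Product: 17 1,1,1,3,3,3-hexafluoropropan-2-yl (3S)-4-{[tert-butyl(dimethyl)silyl]oxy}-3-hydroxy-2-methylidenebutanoate
Conditions: β-isocupreidine (10 mol %), DMF, −55 °C
Reagents that add atoms: none
Why: Enantioselective Morita–Baylis–Hillman reaction: β-isocupreidine with the hexafluoroisopropyl acrylate attacks the aldehyde face that gives (R)-adducts from alkyl aldehydes, which for the CH2OSi substituent is the required (S) descriptor.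

Step 9
Reactants: 17 Morita–Baylis–Hillman adduct
Product: 18 1,1,1,3,3,3-hexafluoropropan-2-yl (3S)-3,4-bis{[tert-butyl(dimethyl)silyl]oxy}-2-methylidenebutanoate
Conditions: TBSOTf, 2,6-lutidine, CH2Cl2, −78 → 0 °C
Reagents that add atoms: tert-butyldimethylsilyl trifluoromethanesulfonate, CC(C)(C)[Si](C)(C)OS(=O)(=O)C(F)(F)F
Why: Silylation of the secondary allylic alcohol with a silyl triflate and a hindered base is fast and leaves the activated ester untouched.

Step 10
Reactants: 18 bis-silyl hexafluoroisopropyl ester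
Product: 19 (3S)-3,4-bis{[tert-butyl(dimethyl)silyl]oxy}-2-methylidenebutanoic acid
Conditions: LiOH·H2O, THF/H2O, 0 °C; then 1 M HCl to pH 3, 0 °C
Reagents that add atoms: lithium hydroxide, [Li+].[OH-]
Why: Saponification of the strongly activated hexafluoroisopropyl ester occurs at 0 °C without conjugate addition or silyl loss, and the carbinol centre is not enolisable.

Step 11
Reactants: 14 decalinol; 19 side-chain acid
Product: 21 tri(propan-2-yl)silyl 2-[(1R,2S,4aS,8aS)-2-{[(3S)-3,4-bis{[tert-butyl(dimethyl)silyl]oxy}-2-methylidenebutanoyl]oxy}-7-{[tert-butyl(dimethyl)silyl]oxymethyl}-4-methylidene-1,2,3,4,4a,5,6,8a-octahydronaphthalen-1-yl]prop-2-enoate, via mixed anhydride 20 (not isolated)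
Conditions: 19, 2,4,6-Cl3C6H2COCl, Et3N, toluene, rt; then 14, DMAP, rt → 40 °C
Reagents that add atoms: none
Why: Yamaguchi esterification through the mixed anhydride acylates the hindered axial 8-OH with retention at C8, and any ester derived from a minor enantiomer of 14 is a diastereomer that is removed by chromatography here.

Step 12
Reactants: 21 fully silylated ester
Product: 22 2-[(1R,2S,4aS,8aS)-2-{[(3S)-3,4-dihydroxy-2-methylidenebutanoyl]oxy}-7-(hydroxymethyl)-4-methylidene-1,2,3,4,4a,5,6,8a-octahydronaphthalen-1-yl]prop-2-enoic acid (CNP0460913.4)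
Conditions: HF·pyridine, pyridine, THF, 0 °C → rt
Reagents that add atoms: none
Why: Global desilylation under buffered, mildly acidic fluoride conditions cleaves the three silyl ethers and the silyl ester without forming an alkoxide that could lactonise the side chain or shift acyl groups.

**Compound list**

1 | 5-bromo-2-methylpent-2-ene | CC(C)=CCCBr | starting material
2 | tert-butyldimethyl(prop-2-yn-1-yloxy)silane | C#CCO[Si](C)(C)C(C)(C)C | starting material
3 | (4-methylpent-3-en-1-yl)magnesium bromide | CC(C)=CCC[Mg]Br | intermediate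
4 | (E)-{3-{[tert-butyl(dimethyl)silyl]oxy}-2-(4-methylpent-3-en-1-yl)prop-1-en-1-yl}copper (MgBr2 complex) | [Cu]/C=C(/CO[Si](C)(C)C(C)(C)C)CCC=C(C)C | intermediate
5 | (E)-tert-butyl{[2-(iodomethylidene)-6-methylhept-5-en-1-yl]oxy}dimethylsilane | I/C=C(/CO[Si](C)(C)C(C)(C)C)CCC=C(C)C | intermediate
6 | 3,3-diethoxyprop-1-yne | C#CC(OCC)OCC | starting material
7 | (4E)-5-{[tert-butyl(dimethyl)silyl]oxymethyl}-1,1-diethoxy-9-methyldeca-4,8-dien-2-yne | CCOC(OCC)C#C/C=C(/CO[Si](C)(C)C(C)(C)C)CCC=C(C)C | intermediate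
8 | tributyl[(2E,4E)-5-{[tert-butyl(dimethyl)silyl]oxymethyl}-1,1-diethoxy-9-methyldeca-2,4,8-trien-2-yl]stannane | CCOC(OCC)/C(=C\C=C(\CO[Si](C)(C)C(C)(C)C)CCC=C(C)C)[Sn](CCCC)(CCCC)CCCC | intermediate
9 | 2-bromoprop-2-enoic acid | C=C(Br)C(=O)O | starting material
10 | tri(propan-2-yl)silyl 2-bromoprop-2-enoate | C=C(Br)C(=O)O[Si](C(C)C)(C(C)C)C(C)C | intermediate
11 | tri(propan-2-yl)silyl (3Z,5E)-6-{[tert-butyl(dimethyl)silyl]oxymethyl}-3-(diethoxymethyl)-10-methyl-2-methylideneundeca-3,5,9-trienoate | CCOC(OCC)/C(=C\C=C(\CO[Si](C)(C)C(C)(C)C)CCC=C(C)C)C(=C)C(=O)O[Si](C(C)C)(C(C)C)C(C)C | intermediate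
12 | tri(propan-2-yl)silyl (3Z,5E)-6-{[tert-butyl(dimethyl)silyl]oxymethyl}-3-formyl-10-methyl-2-methylideneundeca-3,5,9-trienoate | O=C/C(=C\C=C(\CO[Si](C)(C)C(C)(C)C)CCC=C(C)C)C(=C)C(=O)O[Si](C(C)C)(C(C)C)C(C)C | intermediate
13 | tri(propan-2-yl)silyl (3R)-3-[(1S,6S)-3-{[tert-butyl(dimethyl)silyl]oxymethyl}-6-(prop-1-en-2-yl)cyclohex-2-en-1-yl]-2-methylidene-4-oxobutanoate | C=C(C(=O)O[Si](C(C)C)(C(C)C)C(C)C)[C@H](C=O)[C@H]1C=C(CO[Si](C)(C)C(C)(C)C)CC[C@@H]1C(C)=C | intermediate
14 | tri(propan-2-yl)silyl 2-[(1R,2S,4aS,8aS)-7-{[tert-butyl(dimethyl)silyl]oxymethyl}-2-hydroxy-4-methylidene-1,2,3,4,4a,5,6,8a-octahydronaphthalen-1-yl]prop-2-enoate | C=C(C(=O)O[Si](C(C)C)(C(C)C)C(C)C)[C@H]1[C@H]2C=C(CO[Si](C)(C)C(C)(C)C)CC[C@@H]2C(=C)C[C@@H]1O | intermediate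
15 | {[tert-butyl(dimethyl)silyl]oxy}acetaldehyde | O=CCO[Si](C)(C)C(C)(C)C | starting material
16 | 1,1,1,3,3,3-hexafluoropropan-2-yl prop-2-enoate | C=CC(=O)OC(C(F)(F)F)C(F)(F)F | starting material
17 | 1,1,1,3,3,3-hexafluoropropan-2-yl (3S)-4-{[tert-butyl(dimethyl)silyl]oxy}-3-hydroxy-2-methylidenebutanoate | C=C(C(=O)OC(C(F)(F)F)C(F)(F)F)[C@H](O)CO[Si](C)(C)C(C)(C)C | intermediate
18 | 1,1,1,3,3,3-hexafluoropropan-2-yl (3S)-3,4-bis{[tert-butyl(dimethyl)silyl]oxy}-2-methylidenebutanoate | C=C(C(=O)OC(C(F)(F)F)C(F)(F)F)[C@H](O[Si](C)(C)C(C)(C)C)CO[Si](C)(C)C(C)(C)C | intermediate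
19 | (3S)-3,4-bis{[tert-butyl(dimethyl)silyl]oxy}-2-methylidenebutanoic acid | C=C(C(=O)O)[C@H](O[Si](C)(C)C(C)(C)C)CO[Si](C)(C)C(C)(C)C | intermediate
20 | (3S)-3,4-bis{[tert-butyl(dimethyl)silyl]oxy}-2-methylidenebutanoic 2,4,6-trichlorobenzoic anhydride | C=C(C(=O)OC(=O)c1c(Cl)cc(Cl)cc1Cl)[C@H](O[Si](C)(C)C(C)(C)C)CO[Si](C)(C)C(C)(C)C | intermediate
21 | tri(propan-2-yl)silyl 2-[(1R,2S,4aS,8aS)-2-{[(3S)-3,4-bis{[tert-butyl(dimethyl)silyl]oxy}-2-methylidenebutanoyl]oxy}-7-{[tert-butyl(dimethyl)silyl]oxymethyl}-4-methylidene-1,2,3,4,4a,5,6,8a-octahydronaphthalen-1-yl]prop-2-enoate | C=C(C(=O)O[Si](C(C)C)(C(C)C)C(C)C)[C@H]1[C@H]2C=C(CO[Si](C)(C)C(C)(C)C)CC[C@@H]2C(=C)C[C@@H]1OC(=O)C(=C)[C@H](O[Si](C)(C)C(C)(C)C)CO[Si](C)(C)C(C)(C)C | intermediate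
22 | 2-[(1R,2S,4aS,8aS)-2-{[(3S)-3,4-dihydroxy-2-methylidenebutanoyl]oxy}-7-(hydroxymethyl)-4-methylidene-1,2,3,4,4a,5,6,8a-octahydronaphthalen-1-yl]prop-2-enoic acid | C=C(C(=O)O)[C@H]1[C@H]2C=C(CO)CC[C@@H]2C(=C)C[C@@H]1OC(=O)C(=C)[C@H](O)CO | target

**Step count and risks**

Total steps: 12. Longest linear sequence: 8 (steps 1, 2, 3, 5, 6, 7, 11, 12).

Steps most likely to fail:

1. Step 7 (key bicyclisation). The sense and level of induction by the boron catalyst on a (Z)-trisubstituted enal are untested. Z→E isomerisation of 12 before C–C bond formation would give the C7 epimer. The tertiary cation could be captured by oxygen instead of losing a proton. Fallback, setting out from 12 and coming back at 21: Me2AlCl alone (2 equiv, CH2Cl2, −78 → −20 °C) runs the same two ene closures without a chiral catalyst and gives 14 as a racemate, that is together with its mirror image, the (1S,2R,4aR,8aR)-decalinol F1. Yamaguchi esterification of the mixture with enantiopure 19 via 20 gives 21 together with the diastereomeric ester of the mirror-image core F2, and chromatography separates the two. The absolute configuration then comes from the side-chain acid instead of from the catalyst.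

2. Step 3 (hydrostannation). Tin may go to the wrong alkyne carbon on a conjugated enyne. Fallback, setting out from 7 and coming back at 12: 7 is first hydrolysed (oxalic acid, wet SiO2) to the dienynal (E)-5-{[tert-butyl(dimethyl)silyl]oxymethyl}-9-methyldeca-4,8-dien-2-ynal F3. Hydrostannation of this ynal with Bu3SnH and the zerovalent palladium catalyst Pd(PPh3)4 at 0 °C is governed by the conjugated formyl group, which sends tin to the α-carbon with syn H–Sn delivery, and gives the α-stannyl (Z)-enal F4. Stille coupling of F4 with 10 under the conditions of step 5 gives 12 directly.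

3. Step 11 (esterification). The axial 8-OH is hindered, and DMAP can add to acrylates. Fallback, setting out from 14 and coming back at 22: 14 is acylated with the small acryloyl chloride (Et3N, CH2Cl2, −20 °C) to the 8-O-acrylate F5. The side chain is then grown on the scaffold by a β-isocupreidine-mediated Morita–Baylis–Hillman reaction of F5 with aldehyde 15; only the α-unsubstituted acrylate can react, and the catalyst sets the 3′S carbinol as in step 8, giving the 3′-hydroxy ester F6. HF·pyridine then removes the two silyl ethers and the silyl ester of F6 to give 22.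

**Further compounds**

F1 | step 7 | tri(propan-2-yl)silyl 2-[(1S,2R,4aR,8aR)-7-{[tert-butyl(dimethyl)silyl]oxymethyl}-2-hydroxy-4-methylidene-1,2,3,4,4a,5,6,8a-octahydronaphthalen-1-yl]prop-2-enoate | C=C(C(=O)O[Si](C(C)C)(C(C)C)C(C)C)[C@@H]1[C@@H]2C=C(CO[Si](C)(C)C(C)(C)C)CC[C@H]2C(=C)C[C@H]1O
F2 | step 7 | tri(propan-2-yl)silyl 2-[(1S,2R,4aR,8aR)-2-{[(3S)-3,4-bis{[tert-butyl(dimethyl)silyl]oxy}-2-methylidenebutanoyl]oxy}-7-{[tert-butyl(dimethyl)silyl]oxymethyl}-4-methylidene-1,2,3,4,4a,5,6,8a-octahydronaphthalen-1-yl]prop-2-enoate | C=C(C(=O)O[Si](C(C)C)(C(C)C)C(C)C)[C@@H]1[C@@H]2C=C(CO[Si](C)(C)C(C)(C)C)CC[C@H]2C(=C)C[C@H]1OC(=O)C(=C)[C@H](O[Si](C)(C)C(C)(C)C)CO[Si](C)(C)C(C)(C)C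
F3 | step 3 | (E)-5-{[tert-butyl(dimethyl)silyl]oxymethyl}-9-methyldeca-4,8-dien-2-ynal | O=CC#C/C=C(/CO[Si](C)(C)C(C)(C)C)CCC=C(C)C
F4 | step 3 | (2E,4E)-5-{[tert-butyl(dimethyl)silyl]oxymethyl}-9-methyl-2-(tributylstannyl)deca-2,4,8-trienal | O=C/C(=C\C=C(\CO[Si](C)(C)C(C)(C)C)CCC=C(C)C)[Sn](CCCC)(CCCC)CCCC
F5 | step 11 | tri(propan-2-yl)silyl 2-[(1R,2S,4aS,8aS)-7-{[tert-butyl(dimethyl)silyl]oxymethyl}-4-methylidene-2-(prop-2-enoyloxy)-1,2,3,4,4a,5,6,8a-octahydronaphthalen-1-yl]prop-2-enoate | C=C(C(=O)O[Si](C(C)C)(C(C)C)C(C)C)[C@H]1[C@H]2C=C(CO[Si](C)(C)C(C)(C)C)CC[C@@H]2C(=C)C[C@@H]1OC(=O)C=C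
F6 | step 11 | tri(propan-2-yl)silyl 2-[(1R,2S,4aS,8aS)-2-{[(3S)-4-{[tert-butyl(dimethyl)silyl]oxy}-3-hydroxy-2-methylidenebutanoyl]oxy}-7-{[tert-butyl(dimethyl)silyl]oxymethyl}-4-methylidene-1,2,3,4,4a,5,6,8a-octahydronaphthalen-1-yl]prop-2-enoate | C=C(C(=O)O[Si](C(C)C)(C(C)C)C(C)C)[C@H]1[C@H]2C=C(CO[Si](C)(C)C(C)(C)C)CC[C@@H]2C(=C)C[C@@H]1OC(=O)C(=C)[C@H](O)CO[Si](C)(C)C(C)(C)C
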